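**Retrosynthetic overview**

1. Numbering follows the C15 chain of the target (C1 alkyne CH, C6 CHCl, C7 CHOAc, oxane oxygen between C9 and C13, C15 ethyl CH3). The target comes from O7 acetylation and desilylation of a 3-chloro-oxane, which comes from one-atom ring enlargement of a 2,5-cis oxolane (oxygen on C10 and C13) carrying an activated carbinol on exocyclic C9.
2. Enabling feature: the oxolane oxygen is β to C9 and the C9–O/C10–O pair is threo, so O, C9 and C10 can close a three-membered oxonium ring. Chloride then opens it at C10, so C9–O and C10–Cl both form with inversion; bromine at C12 is trans to the C9 arm and O7 is a silyl ether, so neither can participate.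
3. The C9 carbinol comes from an aldol union at C7–C8 (oxolanyl methyl ketone plus an α-chloroaldehyde carrying the enyne, giving the anti C6–Cl/C7–O pair), then Felkin–Anh reduction at C9.
4. The oxolanyl methyl ketone comes from an aldol at C11–C12 (mono-ketal of butanedione plus (R)-2-chlorobutanal), 1,3-anti reduction, displacement of the C13 chloride by the C10 hydroxyl, and bromide at C12 with inversion.
5. Ring order: the five-membered oxolane is made first (step 8); the six-membered oxane never arises by cyclisation, only by enlargement of the oxolane in step 14.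

Key step: step 14

Assumption: the (2S,5S) antipode of 2,5-diphenylpyrrolidine is taken to give the (R)-α-chloroaldehydes; if the sense of induction is the opposite, the (2R,5R) antipode is used in steps 4 and 5 and nothing else changes.

**Route**

Step 1
Reactants: 1 ethynyltrimethylsilane; 2 (E)-1,2-dichloroethene (fivefold excess)
Product: 3 [(3E)-4-chlorobut-3-en-1-yn-1-yl]trimethylsilane
Conditions: Pd(PPh3)4 (3 mol %), CuI (6 mol %), piperidine, Et2O, 20 °C
Reagents that add atoms: none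
Why: Sonogashira coupling with the dichloroalkene in excess should stop at monosubstitution and keep the E geometry, because oxidative addition of zerovalent palladium to the alkenyl chloride and the following steps are stereoretentive.

Step 2
Reactants: 3 [(3E)-4-chlorobut-3-en-1-yn-1-yl]trimethylsilane; 4 (3-ethoxy-3-oxopropyl)zinc bromide
Product: 5 ethyl (4E)-7-(trimethylsilyl)hept-4-en-6-ynoate
Conditions: Pd(P(t-Bu)3)2 (3 mol %), THF–NMP, 50 °C
Reagents that add atoms: none
Why: Negishi coupling of the alkynyl-activated alkenyl chloride with the ester-bearing alkylzinc reagent is stereoretentive, so the C3=C4 bond should stay E, and the bulky phosphine suppresses β-hydride elimination.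

Step 3
Reactants: 5 ethyl (4E)-7-(trimethylsilyl)hept-4-en-6-ynoate
Product: 6 (4E)-7-(trimethylsilyl)hept-4-en-6-ynal
Conditions: i-Bu2AlH, CH2Cl2, −78 °C; aqueous potassium sodium tartrate
Reagents that add atoms: none
Why: Partial ester reduction should stop at the aldehyde because the aluminium hemiacetal is stable at −78 °C until work-up.

Step 4
Reactants: 6 (4E)-7-(trimethylsilyl)hept-4-en-6-ynal
Product: 7 (2R,4E)-2-chloro-7-(trimethylsilyl)hept-4-en-6-ynal
Conditions: NCS, (2S,5S)-2,5-diphenylpyrrolidine (10 mol %), CH2Cl2, 0 to 20 °C; pentane, filtration; solution used at once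
Reagents that add atoms: N-chlorosuccinimide, O=C1CCC(=O)N1Cl
Why: Enamine-catalysed α-chlorination with the C2-symmetric pyrrolidine should set C6 (R) by shielding one enamine face, and the product is used without chromatography because α-chloroaldehydes epimerise on silica.

Step 5
Reactants: 8 butanal
Product: 9 (2R)-2-chlorobutanal
Conditions: NCS, (2S,5S)-2,5-diphenylpyrrolidine (10 mol %), CH2Cl2, 0 to 20 °C; pentane, filtration; cold solution used at once
Reagents that add atoms: N-chlorosuccinimide, O=C1CCC(=O)N1Cl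
Why: The same enamine-catalysed α-chlorination should set the (R) chloride at the future C13, which is inverted on purpose in step 8.

Step 6
Reactants: 10 3,3-dimethoxybutan-2-one; 9 (2R)-2-chlorobutanal
Product: 12 (5S,6R)-6-chloro-5-hydroxy-2,2-dimethoxyoctan-3-one, via lithium enolate 11 (not isolated)
Conditions: LiN(i-Pr)2, THF, −78 °C; then 9, −78 °C; aqueous NH4Cl
Reagents that add atoms: none
Why: Lithium enolate aldol addition to an α-chloroaldehyde follows the Cornforth (polar Felkin–Anh) model and should give the 1,2-anti chlorohydrin, which sets C12 (S) relative to C13, while the ketal leaves only the C11 methyl group enolisable.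

Step 7
Reactants: 12 (5S,6R)-6-chloro-5-hydroxy-2,2-dimethoxyoctan-3-one
Product: 13 (3S,5S,6R)-6-chloro-2,2-dimethoxyoctane-3,5-diol
Conditions: Me4NBH(OAc)3, MeCN–AcOH, −30 °C
Reagents that add atoms: none
Why: Evans–Saksena reduction delivers hydride intramolecularly from the C12 alkoxyborohydride through a chair transition state and should set C10 (S), 1,3-anti to C12.

Step 8
Reactants: 13 (3S,5S,6R)-6-chloro-2,2-dimethoxyoctane-3,5-diol
Product: 14 (2S,3S,5S)-5-(1,1-dimethoxyethyl)-2-ethyloxolan-3-ol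
Conditions: AgOSO2CF3, Ag2O, THF, 20 °C, dark
Reagents that add atoms: none
Why: Silver-assisted SN2 displacement of the secondary chloride by the C10 hydroxyl (5-exo-tet etherification) should close the oxolane with inversion at C13 and give the 2,3,5-all-cis ring.

Step 9
Reactants: 14 (2S,3S,5S)-5-(1,1-dimethoxyethyl)-2-ethyloxolan-3-ol
Product: 15 (2S,3R,5S)-3-bromo-5-(1,1-dimethoxyethyl)-2-ethyloxolane
Conditions: CBr4, (n-C8H17)3P, 1-methylcyclohexene, toluene, 70 °C
Reagents that add atoms: tetrabromomethane, BrC(Br)(Br)Br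
Why: Appel bromination should displace the activated C12 oxygen with inversion from the open ring face opposite all three substituents, placing bromine trans to the ethyl group and trans to the C10 arm.

Step 10
Reactants: 15 (2S,3R,5S)-3-bromo-5-(1,1-dimethoxyethyl)-2-ethyloxolane
Product: 16 1-[(2S,4R,5S)-4-bromo-5-ethyloxolan-2-yl]ethan-1-one
Conditions: CF3CO2H–H2O, CH2Cl2, 0 °C
Reagents that add atoms: water, O
Why: Acid-catalysed ketal hydrolysis frees the methyl ketone, and at 0 °C the α-alkoxy stereocentre C10 is not expected to enolise.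

Step 11
Reactants: 16 1-[(2S,4R,5S)-4-bromo-5-ethyloxolan-2-yl]ethan-1-one; 7 (2R,4E)-2-chloro-7-(trimethylsilyl)hept-4-en-6-ynal
Product: 18 (3S,4R,6E)-1-[(2S,4R,5S)-4-bromo-5-ethyloxolan-2-yl]-4-chloro-3-hydroxy-9-(trimethylsilyl)non-6-en-8-yn-1-one, via lithium enolate 17 (not isolated)
Conditions: LiN(i-Pr)2, THF, −78 °C; then 7, −78 °C; aqueous NH4Cl
Reagents that add atoms: none
Why: Kinetic deprotonation at the methyl group and aldol addition to the α-chloroaldehyde again follow the Cornforth model and should set C7 (S) anti to the C6 chloride while joining the two halves at C7–C8.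

Step 12
Reactants: 18 (3S,4R,6E)-1-[(2S,4R,5S)-4-bromo-5-ethyloxolan-2-yl]-4-chloro-3-hydroxy-9-(trimethylsilyl)non-6-en-8-yn-1-one
Product: 19 (3S,4R,6E)-1-[(2S,4R,5S)-4-bromo-5-ethyloxolan-2-yl]-3-{[tert-butyl(dimethyl)silyl]oxy}-4-chloro-9-(trimethylsilyl)non-6-en-8-yn-1-one
Conditions: t-BuMe2SiOSO2CF3, 2,6-lutidine, CH2Cl2, −78 °C
Reagents that add atoms: tert-butyldimethylsilyl trifluoromethanesulfonate, CC(C)(C)[Si](C)(C)OS(=O)(=O)C(F)(F)F
Why: Silylation protects O7 as an ether that, unlike an ester, cannot act as a neighbouring group in step 14.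

Step 13
Reactants: 19 (3S,4R,6E)-1-[(2S,4R,5S)-4-bromo-5-ethyloxolan-2-yl]-3-{[tert-butyl(dimethyl)silyl]oxy}-4-chloro-9-(trimethylsilyl)non-6-en-8-yn-1-one
Product: 20 (1S,3S,4R,6E)-1-[(2S,4R,5S)-4-bromo-5-ethyloxolan-2-yl]-3-{[tert-butyl(dimethyl)silyl]oxy}-4-chloro-9-(trimethylsilyl)non-6-en-8-yn-1-ol
Conditions: LiBH(s-Bu)3, THF, −78 °C; aqueous NH4Cl
Reagents that add atoms: none
Why: Felkin–Anh reduction of the α-alkoxy ketone by the bulky, non-chelating borohydride should attack anti to the oxolane C10–O bond and set C9 (S), threo to C10 and 1,3-anti to O7.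

Step 14
Reactants: 20 (1S,3S,4R,6E)-1-[(2S,4R,5S)-4-bromo-5-ethyloxolan-2-yl]-3-{[tert-butyl(dimethyl)silyl]oxy}-4-chloro-9-(trimethylsilyl)non-6-en-8-yn-1-ol
Product: 23 tert-butyl{[(2S,3R,5E)-1-[(2R,3R,5R,6S)-5-bromo-3-chloro-6-ethyloxan-2-yl]-3-chloro-8-(trimethylsilyl)oct-5-en-7-yn-2-yl]oxy}dimethylsilane, via chloromethanesulfonate 21 (not isolated), via oxonium ion 22 (not isolated)
Conditions: ClCH2SO2Cl, 2,6-lutidine, CH2Cl2, 0 °C; filtration through a short silica pad, solvent exchange; ZnCl2, (CF3)2CHOH–ClCH2CH2Cl, 40 °C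
Reagents that add atoms: zinc dichloride, Cl[Zn]Cl (the chloride at C10); chloromethanesulfonyl chloride, ClCS(Cl)(=O)=O (its atoms stay only in 21)
Why: Proposed new method: the C9 chloromethanesulfonate of 21 is ionised with zinc assistance in a strongly ionising, non-nucleophilic solvent, the oxolane oxygen displaces it with inversion at C9 (3-exo-tet closure) to give the fused oxiranium–oxolanium ion 22, and zinc-bound chloride opens 22 at the ring-fusion carbon C10 with inversion, which breaks the old C10–O bond. The closest known reaction type is the Zn(OAc)2-promoted rearrangement–ring expansion of oxolan-2-yl carbinol sulfonates to 3-acyloxyoxanes through the same kind of ion, with halide-terminated relatives in the nitrogen series (prolinol to 3-chloropiperidine) and fluoride-terminated deoxyfluorinative ring expansions; only chloride as the terminating nucleophile is new. The oxane ring is not closed by cyclisation; it arises by enlargement of the oxolane by one atom, with exocyclic C9 entering the ring, and the only ring closure is the transient three-membered one. Both new stereocentres follow stereospecifically from the two inversions: the threo C9/C10 relation and the 2,5-cis oxolane of 20 should become the 2,6-cis oxane with C9 (R) and an axial chloride at C10 (R). The step needs oxygen participation to beat direct SN2 at C9, which is favoured by the absence of free chloride, the β-oxygen that slows SN2 at C9, the non-participating silyl ether at O7 and bromine at C12 lying trans to the C9 arm. It also needs opening at C10 rather than C9, which is expected from the preference of such fused ions for cleavage of the strained ring-fusion bond.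

Step 15
Reactants: 23 tert-butyl{[(2S,3R,5E)-1-[(2R,3R,5R,6S)-5-bromo-3-chloro-6-ethyloxan-2-yl]-3-chloro-8-(trimethylsilyl)oct-5-en-7-yn-2-yl]oxy}dimethylsilane
Product: 24 (2S,3R,5E)-1-[(2R,3R,5R,6S)-5-bromo-3-chloro-6-ethyloxan-2-yl]-3-chlorooct-5-en-7-yn-2-ol
Conditions: n-Bu4NF, AcOH, THF, 0 to 20 °C
Reagents that add atoms: none
Why: Buffered fluoride desilylation cleaves both the alkynyl C–Si bond and the silyl ether, and the acetic acid keeps the freed C7 alkoxide from closing an epoxide onto C6.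

Step 16
Reactants: 24 (2S,3R,5E)-1-[(2R,3R,5R,6S)-5-bromo-3-chloro-6-ethyloxan-2-yl]-3-chlorooct-5-en-7-yn-2-ol
Product: 25 (2S,3R,5E)-1-[(2R,3R,5R,6S)-5-bromo-3-chloro-6-ethyloxan-2-yl]-3-chlorooct-5-en-7-yn-2-yl acetate
Conditions: Ac2O, pyridine, DMAP (cat.), CH2Cl2, 0 °C
Reagents that add atoms: acetic anhydride, CC(=O)OC(C)=O
Why: DMAP-catalysed acylation of the secondary alcohol should give the acetate without touching the halides or the enyne.

**Compound list**

1 | ethynyltrimethylsilane | C#C[Si](C)(C)C | starting material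
2 | (E)-1,2-dichloroethene | Cl/C=C/Cl | starting material
3 | [(3E)-4-chlorobut-3-en-1-yn-1-yl]trimethylsilane | C[Si](C)(C)C#C/C=C/Cl | intermediate
4 | (3-ethoxy-3-oxopropyl)zinc bromide | CCOC(=O)CC[Zn]Br | starting material
5 | ethyl (4E)-7-(trimethylsilyl)hept-4-en-6-ynoate | CCOC(=O)CC/C=C/C#C[Si](C)(C)C | intermediate
6 | (4E)-7-(trimethylsilyl)hept-4-en-6-ynal | O=CCC/C=C/C#C[Si](C)(C)C | intermediate
7 | (2R,4E)-2-chloro-7-(trimethylsilyl)hept-4-en-6-ynal | C[Si](C)(C)C#C/C=C/C[C@@H](Cl)C=O | intermediate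
8 | butanal | CCCC=O | starting material
9 | (2R)-2-chlorobutanal | CC[C@@H](Cl)C=O | intermediate
10 | 3,3-dimethoxybutan-2-one | CC(=O)C(C)(OC)OC | starting material
11 | lithium 3,3-dimethoxybut-1-en-2-olate | [Li+].C=C([O-])C(C)(OC)OC | intermediate
12 | (5S,6R)-6-chloro-5-hydroxy-2,2-dimethoxyoctan-3-one | CC[C@@H](Cl)[C@@H](O)CC(=O)C(C)(OC)OC | intermediate
13 | (3S,5S,6R)-6-chloro-2,2-dimethoxyoctane-3,5-diol | CC[C@@H](Cl)[C@@H](O)C[C@H](O)C(C)(OC)OC | intermediate
14 | (2S,3S,5S)-5-(1,1-dimethoxyethyl)-2-ethyloxolan-3-ol | CC[C@@H]1O[C@@H](C[C@@H]1O)C(C)(OC)OC | intermediate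
15 | (2S,3R,5S)-3-bromo-5-(1,1-dimethoxyethyl)-2-ethyloxolane | CC[C@@H]1O[C@@H](C[C@H]1Br)C(C)(OC)OC | intermediate
16 | 1-[(2S,4R,5S)-4-bromo-5-ethyloxolan-2-yl]ethan-1-one | CC[C@@H]1O[C@@H](C[C@H]1Br)C(C)=O | intermediate
17 | lithium 1-[(2S,4R,5S)-4-bromo-5-ethyloxolan-2-yl]ethen-1-olate | CC[C@@H]1O[C@@H](C[C@H]1Br)C([O-])=C.[Li+] | intermediate
18 | (3S,4R,6E)-1-[(2S,4R,5S)-4-bromo-5-ethyloxolan-2-yl]-4-chloro-3-hydroxy-9-(trimethylsilyl)non-6-en-8-yn-1-one | CC[C@@H]1O[C@@H](C[C@H]1Br)C(=O)C[C@H](O)[C@H](Cl)C/C=C/C#C[Si](C)(C)C | intermediate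
19 | (3S,4R,6E)-1-[(2S,4R,5S)-4-bromo-5-ethyloxolan-2-yl]-3-{[tert-butyl(dimethyl)silyl]oxy}-4-chloro-9-(trimethylsilyl)non-6-en-8-yn-1-one | CC[C@@H]1O[C@@H](C[C@H]1Br)C(=O)C[C@H](O[Si](C)(C)C(C)(C)C)[C@H](Cl)C/C=C/C#C[Si](C)(C)C | intermediate
20 | (1S,3S,4R,6E)-1-[(2S,4R,5S)-4-bromo-5-ethyloxolan-2-yl]-3-{[tert-butyl(dimethyl)silyl]oxy}-4-chloro-9-(trimethylsilyl)non-6-en-8-yn-1-ol | CC[C@@H]1O[C@@H](C[C@H]1Br)[C@@H](O)C[C@H](O[Si](C)(C)C(C)(C)C)[C@H](Cl)C/C=C/C#C[Si](C)(C)C | intermediate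
21 | (1S,3S,4R,6E)-1-[(2S,4R,5S)-4-bromo-5-ethyloxolan-2-yl]-3-{[tert-butyl(dimethyl)silyl]oxy}-4-chloro-9-(trimethylsilyl)non-6-en-8-yn-1-yl chloromethanesulfonate | CC[C@@H]1O[C@@H](C[C@H]1Br)[C@@H](OS(=O)(=O)CCl)C[C@H](O[Si](C)(C)C(C)(C)C)[C@H](Cl)C/C=C/C#C[Si](C)(C)C | intermediate
22 | fused oxiranium–oxolanium ion (1-oxoniabicyclo[3.1.0]hexane; O bonded to C9, C10 and C13; bromine and ethyl on the five-membered ring, C8 side chain on the three-membered ring), chloromethanesulfonate counter-ion | CC[C@@H]1[O+]2[C@@H](C[C@H]1Br)[C@H]2C[C@H](O[Si](C)(C)C(C)(C)C)[C@H](Cl)C/C=C/C#C[Si](C)(C)C.[O-]S(=O)(=O)CCl | intermediate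
23 | tert-butyl{[(2S,3R,5E)-1-[(2R,3R,5R,6S)-5-bromo-3-chloro-6-ethyloxan-2-yl]-3-chloro-8-(trimethylsilyl)oct-5-en-7-yn-2-yl]oxy}dimethylsilane | C[Si](C)(C)C#C/C=C/C[C@@H](Cl)[C@H](C[C@H]1O[C@@H](CC)[C@H](Br)C[C@H]1Cl)O[Si](C)(C)C(C)(C)C | intermediate
24 | (2S,3R,5E)-1-[(2R,3R,5R,6S)-5-bromo-3-chloro-6-ethyloxan-2-yl]-3-chlorooct-5-en-7-yn-2-ol | C#C/C=C/C[C@@H](Cl)[C@H](C[C@H]1O[C@@H](CC)[C@H](Br)C[C@H]1Cl)O | intermediate
25 | (2S,3R,5E)-1-[(2R,3R,5R,6S)-5-bromo-3-chloro-6-ethyloxan-2-yl]-3-chlorooct-5-en-7-yn-2-yl acetate | C#C/C=C/C[C@@H](Cl)[C@H](C[C@H]1O[C@@H](CC)[C@H](Br)C[C@H]1Cl)OC(C)=O | target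

**Step count and risks**

Total step count: 16. Longest linear sequence: 12 steps (8 to 25, steps 5 to 16).

Steps most likely to fail:

1. Step 14 (proposed new method). Chloride may displace the sulfonate directly at C9 without oxygen participation. The oxonium ion may be opened at the exocyclic carbon C9 and return an oxolane. The silyl ether may be lost in the acidic medium, or the fluorinated alcohol may capture the ion. Fallback from 20 to 23 by known chemistry, with oxygen rather than chloride as the terminating nucleophile. Compound 21 is isolated and heated with Zn(OAc)2 in AcOH–H2O–1,4-dioxane at 50 °C, the established rearrangement–ring expansion, which should give the axial C10 acetate (2R,3R,5R,6S)-5-bromo-2-[(2S,3R,5E)-2-{[tert-butyl(dimethyl)silyl]oxy}-3-chloro-8-(trimethylsilyl)oct-5-en-7-yn-1-yl]-6-ethyloxan-3-yl acetate F1, accompanied by some free alcohol. Treatment with i-Bu2AlH at −78 °C converges both on the axial alcohol (2R,3R,5R,6S)-5-bromo-2-[(2S,3R,5E)-2-{[tert-butyl(dimethyl)silyl]oxy}-3-chloro-8-(trimethylsilyl)oct-5-en-7-yn-1-yl]-6-ethyloxan-3-ol F2. Dess–Martin oxidation gives the ketone (2R,5R,6S)-5-bromo-2-[(2S,3R,5E)-2-{[tert-butyl(dimethyl)silyl]oxy}-3-chloro-8-(trimethylsilyl)oct-5-en-7-yn-1-yl]-6-ethyloxan-3-one F3. Reduction with NaBH4 and CeCl3·7H2O in MeOH at −78 °C (axial hydride attack) should give the equatorial alcohol (2R,3S,5R,6S)-5-bromo-2-[(2S,3R,5E)-2-{[tert-butyl(dimethyl)silyl]oxy}-3-chloro-8-(trimethylsilyl)oct-5-en-7-yn-1-yl]-6-ethyloxan-3-ol F4. Appel chlorination (CCl4, (n-C8H17)3P, toluene, 80 °C) with inversion returns to the route at 23.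

2. Step 13. Facial selectivity may be poor if 1,3-induction from the O7 stereocentre opposes the Felkin–Anh sense, and some hydride attack on the secondary bromide is possible. Fallback from 19 to 20: chelation-controlled reduction with Zn(BH4)2 in Et2O at −20 °C (zinc bridging the ketone and the oxolane oxygen) should give the C9 epimer (1R,3S,4R,6E)-1-[(2S,4R,5S)-4-bromo-5-ethyloxolan-2-yl]-3-{[tert-butyl(dimethyl)silyl]oxy}-4-chloro-9-(trimethylsilyl)non-6-en-8-yn-1-ol F5. Mitsunobu esterification (ClCH2CO2H, PPh3, DIAD, toluene) inverts C9 to the ester (1S,3S,4R,6E)-1-[(2S,4R,5S)-4-bromo-5-ethyloxolan-2-yl]-3-{[tert-butyl(dimethyl)silyl]oxy}-4-chloro-9-(trimethylsilyl)non-6-en-8-yn-1-yl chloroacetate F6. Cleavage with i-Bu2AlH at −78 °C gives 20.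

3. Step 11. Proton transfer between the lithium enolate and the α-chloroaldehyde may erode the configuration at C6, base may cause elimination at the C12 bromide, and the anti selectivity may be lowered by the chiral enolate. Fallback from 16 to 18: the ketone is converted with LiN(i-Pr)2 and Me3SiCl at −78 °C into the kinetic silyl enol ether {[1-[(2S,4R,5S)-4-bromo-5-ethyloxolan-2-yl]ethenyl]oxy}trimethylsilane F7. A Mukaiyama aldol addition to 7 (BF3·OEt2, CH2Cl2, −78 °C; hydrolytic work-up) under non-chelating Lewis acid activation should again favour the 1,2-anti chlorohydrin and gives 18.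

Further compounds
F1 | step 14 | (2R,3R,5R,6S)-5-bromo-2-[(2S,3R,5E)-2-{[tert-butyl(dimethyl)silyl]oxy}-3-chloro-8-(trimethylsilyl)oct-5-en-7-yn-1-yl]-6-ethyloxan-3-yl acetate | C[Si](C)(C)C#C/C=C/C[C@@H](Cl)[C@H](C[C@H]1O[C@@H](CC)[C@H](Br)C[C@H]1OC(C)=O)O[Si](C)(C)C(C)(C)C
F2 | step 14 | (2R,3R,5R,6S)-5-bromo-2-[(2S,3R,5E)-2-{[tert-butyl(dimethyl)silyl]oxy}-3-chloro-8-(trimethylsilyl)oct-5-en-7-yn-1-yl]-6-ethyloxan-3-ol | C[Si](C)(C)C#C/C=C/C[C@@H](Cl)[C@H](C[C@H]1O[C@@H](CC)[C@H](Br)C[C@H]1O)O[Si](C)(C)C(C)(C)C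
F3 | step 14 | (2R,5R,6S)-5-bromo-2-[(2S,3R,5E)-2-{[tert-butyl(dimethyl)silyl]oxy}-3-chloro-8-(trimethylsilyl)oct-5-en-7-yn-1-yl]-6-ethyloxan-3-one | C[Si](C)(C)C#C/C=C/C[C@@H](Cl)[C@H](C[C@H]1O[C@@H](CC)[C@H](Br)CC1=O)O[Si](C)(C)C(C)(C)C
F4 | step 14 | (2R,3S,5R,6S)-5-bromo-2-[(2S,3R,5E)-2-{[tert-butyl(dimethyl)silyl]oxy}-3-chloro-8-(trimethylsilyl)oct-5-en-7-yn-1-yl]-6-ethyloxan-3-ol | C[Si](C)(C)C#C/C=C/C[C@@H](Cl)[C@H](C[C@H]1O[C@@H](CC)[C@H](Br)C[C@@H]1O)O[Si](C)(C)C(C)(C)C
F5 | step 13 | (1R,3S,4R,6E)-1-[(2S,4R,5S)-4-bromo-5-ethyloxolan-2-yl]-3-{[tert-butyl(dimethyl)silyl]oxy}-4-chloro-9-(trimethylsilyl)non-6-en-8-yn-1-ol | CC[C@@H]1O[C@@H](C[C@H]1Br)[C@H](O)C[C@H](O[Si](C)(C)C(C)(C)C)[C@H](Cl)C/C=C/C#C[Si](C)(C)C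
F6 | step 13 | (1S,3S,4R,6E)-1-[(2S,4R,5S)-4-bromo-5-ethyloxolan-2-yl]-3-{[tert-butyl(dimethyl)silyl]oxy}-4-chloro-9-(trimethylsilyl)non-6-en-8-yn-1-yl chloroacetate | CC[C@@H]1O[C@@H](C[C@H]1Br)[C@@H](OC(=O)CCl)C[C@H](O[Si](C)(C)C(C)(C)C)[C@H](Cl)C/C=C/C#C[Si](C)(C)C
F7 | step 11 | {[1-[(2S,4R,5S)-4-bromo-5-ethyloxolan-2-yl]ethenyl]oxy}trimethylsilane | CC[C@@H]1O[C@@H](C[C@H]1Br)C(O[Si](C)(C)C)=C
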